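**Retrosynthetic overview**

1. Side chain numbered C1′ (on chromene C2) to C12′; benzene ring = ring A, pyran ring = ring B. The target comes from an enynol by hydroxyl-directed trans-reduction and desilylation, so the E C6′=C7′ alkene is carried as an alkyne.
2. Key disconnection between C5′H2 and C6′: a chromene allylic bromide (rings A and B plus C1′–C5′) and 2,3-epoxygeranyl chloride. In one flask the epoxy chloride fragments to an alkoxide–alkynide dianion (unveiling C8′–OH and C6′≡C7′) and is allylated at C6′ under copper catalysis.
3. The chromene bromide comes from SeO2 oxidation and Appel bromination of a 2-homoprenyl chromene. Ring B is closed once, before the key step, by intramolecular Pd C–O coupling of a Z-allylic tertiary alcohol made by Sonogashira coupling and Lindlar reduction; ring A is bought as 4-amino-3-methylphenol.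
4. Both S stereocentres (chromene C2 and C8′) come from a single Sharpless epoxide of geraniol, because the same chloro-epoxide feeds both halves.
5. Enabling feature: the skipped diene C3′=C4′–C5′H2–C6′H=C7′H with the tertiary carbinol C8′ next to C7′. C6′=C7′–C8′(OH) is the retron of a propargylic alkoxide, so C6′ can be an sp carbanion and O–C8′, C7′, C6′ map onto the oxirane oxygen, CH and CH2Cl of an epoxy chloride, while C5′ is a primary allylic electrophile.

Key step: step 12

Assumption on the chemistry: the chloroalkenyl alkoxide intermediates of steps 3 and 12 are drawn as E-chloroalkenes; either alkene geometry would lead on to the alkynide.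

**Step 1**
Reactants: 1 geraniol
Product: 2 [(2S,3S)-3-methyl-3-(4-methylpent-3-en-1-yl)oxiran-2-yl]methanol
Conditions: Ti(OiPr)4 (5 mol%), L-(+)-diethyl tartrate (7 mol%), t-BuOOH, 4 Å MS, CH2Cl2, −20 °C
Reagents that add atoms: tert-butyl hydroperoxide, CC(C)(C)OO
Why: Sharpless asymmetric epoxidation: the allylic hydroxyl binds the titanium tartrate so only the 2,3-alkene reacts, and L-(+)-tartrate should give the 2S,3S epoxide, fixing the quaternary carbon that becomes both chromene C2 and C8′.

**Step 2**
Reactants: 2 (2S,3S)-2,3-epoxygeraniol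
Product: 3 (2S,3R)-3-(chloromethyl)-2-methyl-2-(4-methylpent-3-en-1-yl)oxirane
Conditions: PPh3, CCl4, NaHCO3 (cat.), reflux
Reagents that add atoms: carbon tetrachloride, ClC(Cl)(Cl)Cl
Why: Appel chlorination of the primary alcohol under neutral conditions should leave the epoxide intact; no stereocentre is touched (the CH descriptor changes from S to R only because CH2Cl now outranks the ring carbon).

**Step 3**
Reactants: 3 chloro-epoxide
Product: 6 (3S)-3,7-dimethyloct-6-en-1-yn-3-ol, via sodium chloroalkenyl alkoxide 4 (not isolated), via disodium alkynide alkoxide 5 (not isolated)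
Conditions: NaNH2 (3.3 equiv), liq. NH3, −33 °C; then NH3 evaporated, Et2O, H2O
Reagents that add atoms: none
Why: Base-induced fragmentation of a 2,3-epoxy chloride to a propargylic alcohol with an alkali-metal amide in liquid ammonia, chosen here because only the free alkynol is wanted (deprotonation at CH2Cl, β-elimination opening the oxirane to 4, dehydrochlorination and metalation to 5); the C–O bond at the quaternary carbon is never broken, so the S configuration should be retained.

**Step 4**
Reactants: 7 4-amino-3-methylphenol
Product: 8 2-methyl-4-[(triisopropylsilyl)oxy]aniline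
Conditions: i-Pr3SiCl, imidazole, DMF, 0 °C → rt
Reagents that add atoms: triisopropylsilyl chloride, CC(C)[Si](Cl)(C(C)C)C(C)C
Why: Silyl ether formation: the phenol oxygen is silylated selectively, since any N-silyl species hydrolyses on work-up, and the bulky aryl silyl ether should survive all later steps up to fluoride cleavage.

**Step 5**
Reactants: 8 silyloxy aniline
Product: 9 2-iodo-6-methyl-4-[(triisopropylsilyl)oxy]aniline
Conditions: N-iodosuccinimide, MeCN, 0 °C, dark
Reagents that add atoms: N-iodosuccinimide, O=C1CCC(=O)N1I
Why: Electrophilic aromatic iodination directed by the amino group to its only free ortho position (para carries the silyloxy group, the other ortho the methyl group).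

**Step 6**
Reactants: 9 iodoaniline
Product: 11 (4-bromo-3-iodo-5-methylphenoxy)triisopropylsilane, via arenediazonium bromide 10 (not isolated)
Conditions: t-BuONO, CuBr2, MeCN, 0 °C → rt
Reagents that add atoms: copper dibromide, Br[Cu]Br
Why: Sandmeyer-type bromodeamination under non-aqueous conditions: diazotisation by the alkyl nitrite and copper-mediated bromine transfer replace nitrogen at the same carbon, and the acid-free medium should spare the silyl ether and the C–I bond.

**Step 7**
Reactants: 6 (S)-dehydrolinalool; 11 bromo-iodo-arene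
Product: 12 (3S)-1-[2-bromo-3-methyl-5-(triisopropylsilyloxy)phenyl]-3,7-dimethyloct-6-en-1-yn-3-ol
Conditions: PdCl2(PPh3)2 (3 mol%), CuI (copper monoiodide, 5 mol%), Et3N, THF, rt
Reagents that add atoms: none
Why: Sonogashira coupling: oxidative addition of zerovalent palladium at C–I should be far faster than at the hindered C–Br bond, the free tertiary hydroxyl is tolerated and the stereocentre is not involved.

**Step 8**
Reactants: 12 aryl alkynyl carbinol
Product: 13 (1Z,3S)-1-[2-bromo-3-methyl-5-(triisopropylsilyloxy)phenyl]-3,7-dimethylocta-1,6-dien-3-ol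
Conditions: H2 (1 atm), Pd/CaCO3 poisoned with Pb(OAc)2 (Lindlar catalyst), quinoline, EtOAc, rt
Reagents that add atoms: none
Why: Lindlar semi-hydrogenation: syn addition of hydrogen to the alkyne should give the Z-alkene, while the trisubstituted alkene, the aryl bromide and the silyl ether are left alone by the poisoned catalyst.

**Step 9**
Reactants: 13 Z-allylic tertiary alcohol
Product: 14 triisopropyl{[(2S)-2,8-dimethyl-2-(4-methylpent-3-en-1-yl)-2H-chromen-6-yl]oxy}silane
Conditions: Pd(OAc)2 (5 mol%), 2-(di-tert-butylphosphino)-1,1′-binaphthyl (6 mol%), Cs2CO3, toluene, 80 °C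
Reagents that add atoms: none
Why: Intramolecular Buchwald–Hartwig-type C–O coupling closes ring B: the Z-alkene holds the tertiary alkoxide next to the aryl–palladium bond, a tertiary alkoxide cannot undergo β-hydride elimination, and the stereocentre keeps its C–O bond, so chromene C2 should be S.

**Step 10**
Reactants: 14 homoprenyl chromene
Product: 15 (2E)-5-[(2S)-2,8-dimethyl-6-(triisopropylsilyloxy)-2H-chromen-2-yl]-2-methylpent-2-en-1-ol
Conditions: SeO2 (0.3 equiv), t-BuOOH, salicylic acid (cat.), CH2Cl2, 0 °C → rt, stopped before over-oxidation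
Reagents that add atoms: selenium dioxide, O=[Se]=O (substoichiometric oxygen carrier) and tert-butyl hydroperoxide, CC(C)(C)OO (stoichiometric oxygen source)
Why: SeO2 allylic oxidation (ene reaction, then 2,3-sigmatropic shift) should hydroxylate the E-methyl group of the terminal trisubstituted alkene; the chromene alkene has no allylic hydrogen (C2 is quaternary) and should stay untouched.

**Step 11**
Reactants: 15 allylic alcohol
Product: 16 {[(2S)-2-[(3E)-5-bromo-4-methylpent-3-en-1-yl]-2,8-dimethyl-2H-chromen-6-yl]oxy}triisopropylsilane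
Conditions: CBr4, PPh3, CH2Cl2, 0 °C
Reagents that add atoms: carbon tetrabromide, BrC(Br)(Br)Br
Why: Appel bromination of the primary allylic alcohol under neutral conditions should keep the E geometry, the silyl ether and the chromene.

**Step 12**
Reactants: 3 chloro-epoxide (1.3 equiv); 16 chromene allylic bromide
Product: 19 (6S,10E)-13-[(2S)-2,8-dimethyl-6-(triisopropylsilyloxy)-2H-chromen-2-yl]-2,6,10-trimethyltrideca-2,10-dien-7-yn-6-ol, via lithium chloroalkenyl alkoxide 17 (not isolated), via dilithio alkynide alkoxide 18 (not isolated)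
Conditions: 3, n-BuLi (3.0 equiv per 3), THF, −78 → −20 °C; then CuI (copper monoiodide, 10 mol%), 16, −20 °C → rt; then H2O
Reagents that add atoms: none
Why: n-BuLi deprotonates CH2Cl of 3, the carbanion opens the oxirane by β-elimination to alkoxide 17, a second equivalent eliminates LiCl to the alkyne and a third metalates it to dianion 18, whose alkynide is passed to monovalent copper and displaces the primary allylic bromide of 16 to form the C5′–C6′ bond. The closest known reaction types are the base-induced fragmentation of 2,3-epoxy chlorides to propargylic alcohols with trapping of the alkynide in the same flask, and the copper-catalysed allylation of propargylic alkoxide–alkynide dianions with allylic halides to give 1,4-enynes. No ring is closed here; the temporary oxirane ring is opened and the chlorine activating group is expelled. No new stereocentre is created: the S configuration at C8′ is carried over from the Sharpless epoxide because its C–O bond is never broken. The step needs C- over O-allylation (a soft copper alkynide against a hard, hindered tertiary lithium alkoxide), attack at CH2Br rather than SN2′ attack at the more hindered CH terminus, retention of the E geometry of 16, and no alkyllithium left when 16 is added (secured by the exact 3:1 base stoichiometry). The alkyne is the temporary higher oxidation level that makes C6′ nucleophilic, and it is taken down to the E-alkene in step 13.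

**Step 13**
Reactants: 19 enynol
Product: 20 (6S,7E,10E)-13-[(2S)-2,8-dimethyl-6-(triisopropylsilyloxy)-2H-chromen-2-yl]-2,6,10-trimethyltrideca-2,7,10-trien-6-ol
Conditions: NaAlH2(OCH2CH2OCH3)2 (Red-Al), THF, 0 → 40 °C; then H2O
Reagents that add atoms: none
Why: Hydroxyl-directed trans-hydroalumination of a propargylic alcohol: the aluminium alkoxide delivers hydride intramolecularly in an anti sense, and protonolysis should give only the E-alkene, while the isolated alkenes, the chromene and the aryl silyl ether are not reduced.

**Step 14**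
Reactants: 20 silyl ether of the target
Product: 21 (2S)-2-[(3E,6E,8S)-8-hydroxy-4,8,12-trimethyltrideca-3,6,11-trien-1-yl]-2,8-dimethyl-2H-chromen-6-ol
Conditions: Bu4NF, AcOH (1:1), THF, 0 °C, argon
Reagents that add atoms: none
Why: Fluoride cleavage of the aryl silyl ether; the acetic acid buffer keeps the electron-rich phenol from air oxidation as its phenoxide, and the tertiary allylic alcohol, skipped diene and chromene are inert to fluoride.

**Compound list**

1 | geraniol, (2E)-3,7-dimethylocta-2,6-dien-1-ol | CC(C)=CCC/C(C)=C/CO | starting material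
2 | [(2S,3S)-3-methyl-3-(4-methylpent-3-en-1-yl)oxiran-2-yl]methanol | CC(C)=CCC[C@]1(C)O[C@H]1CO | intermediate
3 | (2S,3R)-3-(chloromethyl)-2-methyl-2-(4-methylpent-3-en-1-yl)oxirane | CC(C)=CCC[C@]1(C)O[C@H]1CCl | intermediate
4 | sodium (1E,3S)-1-chloro-3,7-dimethylocta-1,6-dien-3-olate | CC(C)=CCC[C@](C)(O[Na])/C=C/Cl | intermediate (not isolated)
5 | disodium salt of (3S)-3,7-dimethyloct-6-en-1-yn-3-ol (alkoxide and alkynide) | CC(C)=CCC[C@](C)(O[Na])C#C[Na] | intermediate (not isolated)
6 | (3S)-3,7-dimethyloct-6-en-1-yn-3-ol | CC(C)=CCC[C@](C)(O)C#C | intermediate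
7 | 4-amino-3-methylphenol | Cc1cc(O)ccc1N | starting material
8 | 2-methyl-4-[(triisopropylsilyl)oxy]aniline | Cc1cc(O[Si](C(C)C)(C(C)C)C(C)C)ccc1N | intermediate
9 | 2-iodo-6-methyl-4-[(triisopropylsilyl)oxy]aniline | Cc1cc(O[Si](C(C)C)(C(C)C)C(C)C)cc(I)c1N | intermediate
10 | 2-iodo-6-methyl-4-[(triisopropylsilyl)oxy]benzenediazonium bromide | Cc1cc(O[Si](C(C)C)(C(C)C)C(C)C)cc(I)c1[N+]#N.[Br-] | intermediate (not isolated)
11 | (4-bromo-3-iodo-5-methylphenoxy)triisopropylsilane | Cc1cc(O[Si](C(C)C)(C(C)C)C(C)C)cc(I)c1Br | intermediate
12 | (3S)-1-[2-bromo-3-methyl-5-(triisopropylsilyloxy)phenyl]-3,7-dimethyloct-6-en-1-yn-3-ol | CC(C)=CCC[C@](C)(O)C#Cc1cc(O[Si](C(C)C)(C(C)C)C(C)C)cc(C)c1Br | intermediate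
13 | (1Z,3S)-1-[2-bromo-3-methyl-5-(triisopropylsilyloxy)phenyl]-3,7-dimethylocta-1,6-dien-3-ol | CC(C)=CCC[C@](C)(O)/C=C\c1cc(O[Si](C(C)C)(C(C)C)C(C)C)cc(C)c1Br | intermediate
14 | triisopropyl{[(2S)-2,8-dimethyl-2-(4-methylpent-3-en-1-yl)-2H-chromen-6-yl]oxy}silane | CC(C)=CCC[C@@]1(C)C=Cc2cc(O[Si](C(C)C)(C(C)C)C(C)C)cc(C)c2O1 | intermediate
15 | (2E)-5-[(2S)-2,8-dimethyl-6-(triisopropylsilyloxy)-2H-chromen-2-yl]-2-methylpent-2-en-1-ol | OC/C(C)=C/CC[C@@]1(C)C=Cc2cc(O[Si](C(C)C)(C(C)C)C(C)C)cc(C)c2O1 | intermediate
16 | {[(2S)-2-[(3E)-5-bromo-4-methylpent-3-en-1-yl]-2,8-dimethyl-2H-chromen-6-yl]oxy}triisopropylsilane | BrC/C(C)=C/CC[C@@]1(C)C=Cc2cc(O[Si](C(C)C)(C(C)C)C(C)C)cc(C)c2O1 | intermediate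
17 | lithium (1E,3S)-1-chloro-3,7-dimethylocta-1,6-dien-3-olate | CC(C)=CCC[C@](C)(O[Li])/C=C/Cl | intermediate (not isolated)
18 | dilithium salt of (3S)-3,7-dimethyloct-6-en-1-yn-3-ol (alkoxide and alkynide) | CC(C)=CCC[C@](C)(O[Li])C#C[Li] | intermediate (not isolated)
19 | (6S,10E)-13-[(2S)-2,8-dimethyl-6-(triisopropylsilyloxy)-2H-chromen-2-yl]-2,6,10-trimethyltrideca-2,10-dien-7-yn-6-ol | CC(C)=CCC[C@](C)(O)C#CC/C(C)=C/CC[C@@]1(C)C=Cc2cc(O[Si](C(C)C)(C(C)C)C(C)C)cc(C)c2O1 | intermediate
20 | (6S,7E,10E)-13-[(2S)-2,8-dimethyl-6-(triisopropylsilyloxy)-2H-chromen-2-yl]-2,6,10-trimethyltrideca-2,7,10-trien-6-ol | CC(C)=CCC[C@](C)(O)/C=C/C/C(C)=C/CC[C@@]1(C)C=Cc2cc(O[Si](C(C)C)(C(C)C)C(C)C)cc(C)c2O1 | intermediate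
21 | (2S)-2-[(3E,6E,8S)-8-hydroxy-4,8,12-trimethyltrideca-3,6,11-trien-1-yl]-2,8-dimethyl-2H-chromen-6-ol | CC(C)=CCC[C@](C)(O)/C=C/C/C(C)=C/CC[C@@]1(C)C=Cc2cc(O)cc(C)c2O1 | target

**Step count**

Total: 14 steps. Longest linear sequence: 11 steps (steps 1, 2, 3, 7, 8, 9, 10, 11, 12, 13, 14; the arene branch through steps 4, 5, 6 is equally long).

**Steps most likely to fail, with fallbacks**

Step 12. The fragmentation may be incomplete, leaving alkyllithium that attacks the bromide. The alkynide may also attack in the SN2′ sense or the alkoxide may be allylated, and the new 1,4-enyne may drift into conjugation under the basic conditions. The fallback moves the nucleophile from an sp to an sp2 carbon and sets out from alkyne 6. Syn-hydrostannation with Bu3SnH and PdCl2(PPh3)2 in THF at 0 °C should put tin on the terminal carbon, away from the quaternary carbinol, to give (1E,3S)-3,7-dimethyl-1-(tributylstannyl)octa-1,6-dien-3-ol F1. Stille coupling of this stannane with bromide 16 (Pd2(dba)3, AsPh3, THF/DMF, rt → 45 °C) joins the same two carbons at the less substituted allyl terminus with both alkene geometries kept. This comes back to the route at 20, so step 13 is not needed.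

Step 9. The styrenyl alkene may isomerise from Z to E under the basic palladium conditions, which puts the alkoxide out of reach, or the doubly activated tertiary allylic C–O bond may ionise before ring closure. The fallback takes the alkene out of the tether and sets out from 13. Diimide reduction (TsNHNH2, NaOAc, DME/H2O, reflux) should saturate only the cis-disubstituted styrenyl alkene, giving (3S)-1-[2-bromo-3-methyl-5-(triisopropylsilyloxy)phenyl]-3,7-dimethyloct-6-en-3-ol F2. The same Pd(OAc)2/phosphine/Cs2CO3 etherification, now on a saturated bromoaryl tertiary alcohol, closes ring B to triisopropyl{[(2S)-2,8-dimethyl-2-(4-methylpent-3-en-1-yl)chroman-6-yl]oxy}silane F3. Dehydrogenation with DDQ (benzene, reflux; hydride abstraction from benzylic C4 assisted by the ring oxygen) reinstalls the C3=C4 alkene and comes back to the route at 14.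

Step 10. The oxidation may run on to the enal and acid, attack the Z-methyl group, or degrade the electron-rich chromene under the peroxide. The fallback replaces C–H oxidation by olefin cross-metathesis and sets out from 14. Methacrolein with the second-generation Hoveyda–Grubbs catalyst, RuCl2(H2IMes)(=CH–C6H4–2-OiPr), in CH2Cl2 at 40 °C should exchange the isopropylidene terminus for the E-enal, giving (2E)-5-[(2S)-2,8-dimethyl-6-(triisopropylsilyloxy)-2H-chromen-2-yl]-2-methylpent-2-enal F4; the ring alkene next to the quaternary carbon should not take part. Luche reduction (NaBH4, CeCl3·7H2O, MeOH, 0 °C) then comes back to the route at 15.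

**Further compounds**

F1 | step 12 | (1E,3S)-3,7-dimethyl-1-(tributylstannyl)octa-1,6-dien-3-ol | CC(C)=CCC[C@](C)(O)/C=C/[Sn](CCCC)(CCCC)CCCC
F2 | step 9 | (3S)-1-[2-bromo-3-methyl-5-(triisopropylsilyloxy)phenyl]-3,7-dimethyloct-6-en-3-ol | CC(C)=CCC[C@](C)(O)CCc1cc(O[Si](C(C)C)(C(C)C)C(C)C)cc(C)c1Br
F3 | step 9 | triisopropyl{[(2S)-2,8-dimethyl-2-(4-methylpent-3-en-1-yl)chroman-6-yl]oxy}silane | CC(C)=CCC[C@@]1(C)CCc2cc(O[Si](C(C)C)(C(C)C)C(C)C)cc(C)c2O1
F4 | step 10 | (2E)-5-[(2S)-2,8-dimethyl-6-(triisopropylsilyloxy)-2H-chromen-2-yl]-2-methylpent-2-enal | O=C/C(C)=C/CC[C@@]1(C)C=Cc2cc(O[Si](C(C)C)(C(C)C)C(C)C)cc(C)c2O1
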